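**Retrosynthetic overview**

- The target is the C8 methacrylate of a ten-membered α-methylene lactone carrying the cis-4,5-epoxide, the C9 acetate and the ring-cis C1=C10 enoate.
- Key disconnection: C6–C7 together with the lactone C–O bond. A seco epoxy-aldehyde bearing a (Z)-2-(bromomethyl)enoate is closed by chromium-mediated allylation, and the resulting alkoxide lactonizes, so carbocycle and γ-lactone form in one operation.
- The seco chain comes from C9–C10 coupling of a (Z)-α-iodo enoate with a glycerate-derived aldehyde (then oxidation/reduction to fix C9), followed by C7–C11 coupling with 2-bromoacrylate and SN2′ bromination.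
- Stereochemistry: C4/C5 from Sharpless epoxidation of nerol, C8 from methyl (S)-glycerate, C9 by oxazaborolidine reduction, C6/C7 in the ring closure.
- Ring order: oxirane first, then ten-membered ring and lactone together.

Assumption: germacrane numbering (C1–C10 ring, C11–C13 lactone unit, C14 ester carbon, C15 methyl) is used for positions; all three starting materials are purchased.

**Step 1**
Reactants: 1 nerol [(2Z)-3,7-dimethylocta-2,6-dien-1-ol]
Product: 2 [(2S,3R)-3-methyl-3-(4-methylpent-3-en-1-yl)oxiran-2-yl]methanol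
Conditions: Ti(OiPr)4 (10 mol %), L-(+)-diethyl tartrate (12 mol %), tBuOOH, 4 Å molecular sieves, CH2Cl2, −20 °C
Reagents that add atoms: tert-butyl hydroperoxide, CC(C)(C)OO
Why: Sharpless asymmetric epoxidation of the primary allylic alcohol delivers oxygen to one face of the Z-trisubstituted alkene only, setting C5 (S) and C4 (R) with C3 and C6 cis on the oxirane as in the target, while the isolated 6,7-alkene is untouched.

**Step 2**
Reactants: 2 [(2S,3R)-3-methyl-3-(4-methylpent-3-en-1-yl)oxiran-2-yl]methanol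
Product: 3 (2S,3R)-2-[(4-methoxybenzyloxy)methyl]-3-methyl-3-(4-methylpent-3-en-1-yl)oxirane
Conditions: NaH, 4-methoxybenzyl chloride, Bu4NI (cat.), THF, 0 °C to rt
Reagents that add atoms: 4-methoxybenzyl chloride, COc1ccc(CCl)cc1
Why: Williamson ether synthesis on the primary alkoxide (alkylation outruns Payne rearrangement at 0 °C) masks the C6 hydroxyl through steps 3–14 and touches no stereocentre.

**Step 3**
Reactants: 3 (2S,3R)-2-[(4-methoxybenzyloxy)methyl]-3-methyl-3-(4-methylpent-3-en-1-yl)oxirane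
Product: 5 3-[(2R,3S)-3-[(4-methoxybenzyloxy)methyl]-2-methyloxiran-2-yl]propanal, via ozonide 4 (not isolated)
Conditions: O3, CH2Cl2, −78 °C (stopped at first excess); then Me2S, −78 °C to rt
Reagents that add atoms: ozone, [O-][O+]=O
Why: Ozonolysis of the only C=C bond and reductive cleavage of the ozonide by Me2S give the C1 aldehyde; epoxide and PMB ether survive brief exposure at −78 °C and no stereocentre is affected.

**Step 4**
Reactants: 5 3-[(2R,3S)-3-[(4-methoxybenzyloxy)methyl]-2-methyloxiran-2-yl]propanal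
Product: 6 methyl (2Z)-2-iodo-5-[(2R,3S)-3-[(4-methoxybenzyloxy)methyl]-2-methyloxiran-2-yl]pent-2-enoate
Conditions: Ph3P=CHCO2Me, N-iodosuccinimide, CH2Cl2, −20 °C; then 5, −20 °C to rt
Reagents that add atoms: methyl (triphenylphosphoranylidene)acetate, COC(=O)C=P(c1ccccc1)(c1ccccc1)c1ccccc1; N-iodosuccinimide, O=C1CCC(=O)N1I
Why: One-pot ylide iodination and Wittig olefination; the stabilised iodo-ylide places the ester trans to the alkyl chain, giving the (Z)-iodoalkene whose geometry later becomes the ring-cis C1=C10 bond.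

**Step 5**
Reactants: 7 methyl (4S)-2,2-dimethyl-1,3-dioxolane-4-carboxylate
Product: 8 methyl (2S)-2,3-dihydroxypropanoate
Conditions: TsOH·H2O (cat.), MeOH, rt
Reagents that add atoms: none
Why: Acid-catalysed transketalisation to methanol releases the diol without touching the ester or the chiral-pool stereocentre that becomes C8.

**Step 6**
Reactants: 8 methyl (2S)-2,3-dihydroxypropanoate
Product: 9 methyl (2S)-2,3-bis(triethylsilyloxy)propanoate
Conditions: Et3SiCl (2.4 equiv), imidazole, DMF, 0 °C to rt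
Reagents that add atoms: chlorotriethylsilane, CC[Si](Cl)(CC)CC
Why: Standard silylation of both hydroxyls; the primary TES ether is the later handle for C7 and the secondary one keeps O8 a poor leaving group, with no stereochemical change.

**Step 7**
Reactants: 9 methyl (2S)-2,3-bis(triethylsilyloxy)propanoate
Product: 10 (2S)-2,3-bis(triethylsilyloxy)propanal
Conditions: iBu2AlH (1.1 equiv), CH2Cl2, −78 °C
Reagents that add atoms: none
Why: Low-temperature half-reduction of the ester proceeds through a tetrahedral aluminium hemiacetal that collapses only on work-up, giving the configurationally intact α-silyloxy aldehyde.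

**Step 8**
Reactants: 6 methyl (2Z)-2-iodo-5-[(2R,3S)-3-[(4-methoxybenzyloxy)methyl]-2-methyloxiran-2-yl]pent-2-enoate; 10 (2S)-2,3-bis(triethylsilyloxy)propanal
Product: 11 methyl (2E)-2-[(2S)-1-hydroxy-2,3-bis(triethylsilyloxy)propyl]-5-[(2R,3S)-3-[(4-methoxybenzyloxy)methyl]-2-methyloxiran-2-yl]pent-2-enoate (both C9 epimers)
Conditions: CrCl2 (5 equiv), NiCl2 (1 mol %), DMSO, rt
Reagents that add atoms: none
Why: Nozaki–Hiyama–Kishi coupling: zerovalent nickel inserts into the carbon–iodine bond with retention of geometry and the alkenyl trivalent chromium species adds to the aldehyde to form C9–C10; C9 forms unselectively (Felkin-type anti epimer major) and is corrected in steps 9 and 10.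

**Step 9**
Reactants: 11 methyl (2E)-2-[(2S)-1-hydroxy-2,3-bis(triethylsilyloxy)propyl]-5-[(2R,3S)-3-[(4-methoxybenzyloxy)methyl]-2-methyloxiran-2-yl]pent-2-enoate
Product: 12 methyl (2E)-2-[(2S)-2,3-bis(triethylsilyloxy)propanoyl]-5-[(2R,3S)-3-[(4-methoxybenzyloxy)methyl]-2-methyloxiran-2-yl]pent-2-enoate
Conditions: Dess–Martin periodinane, pyridine, CH2Cl2, 0 °C; used at once
Reagents that add atoms: none
Why: Dess–Martin oxidation of the allylic alcohol erases the uncontrolled C9 centre under buffered conditions that leave C8 intact; immediate use keeps the C1=C10 geometry from equilibrating.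

**Step 10**
Reactants: 12 methyl (2E)-2-[(2S)-2,3-bis(triethylsilyloxy)propanoyl]-5-[(2R,3S)-3-[(4-methoxybenzyloxy)methyl]-2-methyloxiran-2-yl]pent-2-enoate
Product: 13 methyl (2E)-2-[(1S,2S)-1-hydroxy-2,3-bis(triethylsilyloxy)propyl]-5-[(2R,3S)-3-[(4-methoxybenzyloxy)methyl]-2-methyloxiran-2-yl]pent-2-enoate
Conditions: (S)-1-methyl-3,3-diphenyltetrahydro-1H,3H-pyrrolo[1,2-c][1,3,2]oxazaborole (1 equiv), catecholborane, toluene, −78 °C
Reagents that add atoms: none
Why: Corey–Bakshi–Shibata reduction (1,2-selective at −78 °C): with the alkenyl arm as the larger group the oxazaborolidine delivers hydride to the face giving 9S, the same sense as Felkin–Anh attack anti to the C8–OSi bond, so the 8,9-syn pattern results.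

**Step 11**
Reactants: 13 methyl (2E)-2-[(1S,2S)-1-hydroxy-2,3-bis(triethylsilyloxy)propyl]-5-[(2R,3S)-3-[(4-methoxybenzyloxy)methyl]-2-methyloxiran-2-yl]pent-2-enoate
Product: 14 methyl (2E)-2-[(1S,2S)-1-acetoxy-2,3-bis(triethylsilyloxy)propyl]-5-[(2R,3S)-3-[(4-methoxybenzyloxy)methyl]-2-methyloxiran-2-yl]pent-2-enoate
Conditions: Ac2O, 4-(dimethylamino)pyridine (cat.), pyridine, CH2Cl2, 0 °C
Reagents that add atoms: acetic anhydride, CC(=O)OC(C)=O
Why: Nucleophile-catalysed acylation of the only free hydroxyl installs the C9 acetate of the target with retention.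

**Step 12**
Reactants: 14 methyl (2E)-2-[(1S,2S)-1-acetoxy-2,3-bis(triethylsilyloxy)propyl]-5-[(2R,3S)-3-[(4-methoxybenzyloxy)methyl]-2-methyloxiran-2-yl]pent-2-enoate
Product: 15 methyl (2E)-2-[(1S,2R)-1-acetoxy-3-oxo-2-(triethylsilyloxy)propyl]-5-[(2R,3S)-3-[(4-methoxybenzyloxy)methyl]-2-methyloxiran-2-yl]pent-2-enoate
Conditions: (COCl)2, DMSO, CH2Cl2, −78 to −30 °C; then Et3N, −78 °C; used crude
Reagents that add atoms: none
Why: Swern oxidation in which the chlorosulfonium reagent exchanges selectively with the unhindered primary triethylsilyl ether and oxidises it directly to the aldehyde, leaving the secondary TES ether, PMB ether and epoxide; low temperature preserves C8 and limits β-elimination of the acetate.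

**Step 13**
Reactants: 15 methyl (2E)-2-[(1S,2R)-1-acetoxy-3-oxo-2-(triethylsilyloxy)propyl]-5-[(2R,3S)-3-[(4-methoxybenzyloxy)methyl]-2-methyloxiran-2-yl]pent-2-enoate; 16 methyl 2-bromoprop-2-enoate
Product: 17 methyl (4S,5S,6E)-5-acetoxy-3-hydroxy-6-(methoxycarbonyl)-2-methylidene-9-[(2R,3S)-3-[(4-methoxybenzyloxy)methyl]-2-methyloxiran-2-yl]-4-(triethylsilyloxy)non-6-enoate (both C7 epimers)
Conditions: CrCl2 (5 equiv), NiCl2 (2 mol %), DMF, 0 °C to rt
Reagents that add atoms: none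
Why: Nozaki–Hiyama–Kishi coupling of the 2-bromoacrylate (a non-basic equivalent of the Morita–Baylis–Hillman reaction) forms C7–C11 without β-elimination of the acetate; the new C7 carbinol centre forms as a mixture and is destroyed in step 14.

**Step 14**
Reactants: 17 methyl (4S,5S,6E)-5-acetoxy-3-hydroxy-6-(methoxycarbonyl)-2-methylidene-9-[(2R,3S)-3-[(4-methoxybenzyloxy)methyl]-2-methyloxiran-2-yl]-4-(triethylsilyloxy)non-6-enoate
Product: 18 methyl (2Z,4S,5S,6E)-5-acetoxy-2-(bromomethyl)-6-(methoxycarbonyl)-9-[(2R,3S)-3-[(4-methoxybenzyloxy)methyl]-2-methyloxiran-2-yl]-4-(triethylsilyloxy)nona-2,6-dienoate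
Conditions: N-bromosuccinimide, Me2S, CH2Cl2, −20 to 0 °C
Reagents that add atoms: N-bromosuccinimide, O=C1CCC(=O)N1Br
Why: Corey–Kim-type activation of the allylic alcohol and SN2′ attack of bromide give the rearranged primary allylic bromide as the thermodynamically preferred (Z)-2-(bromomethyl)enoate (C8 trans to the ester), removing the C7 stereocentre.

**Step 15**
Reactants: 18 methyl (2Z,4S,5S,6E)-5-acetoxy-2-(bromomethyl)-6-(methoxycarbonyl)-9-[(2R,3S)-3-[(4-methoxybenzyloxy)methyl]-2-methyloxiran-2-yl]-4-(triethylsilyloxy)nona-2,6-dienoate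
Product: 19 methyl (2Z,4S,5S,6E)-5-acetoxy-2-(bromomethyl)-9-[(2R,3S)-3-(hydroxymethyl)-2-methyloxiran-2-yl]-6-(methoxycarbonyl)-4-(triethylsilyloxy)nona-2,6-dienoate
Conditions: DDQ, CH2Cl2/H2O (10:1), 0 °C
Reagents that add atoms: none
Why: Oxidative PMB cleavage (hydride abstraction from the electron-rich benzylic position, then hydrolysis) frees the C6 hydroxyl without affecting the allylic bromide, silyl ether, acetate or epoxide.

**Step 16**
Reactants: 19 methyl (2Z,4S,5S,6E)-5-acetoxy-2-(bromomethyl)-9-[(2R,3S)-3-(hydroxymethyl)-2-methyloxiran-2-yl]-6-(methoxycarbonyl)-4-(triethylsilyloxy)nona-2,6-dienoate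
Product: 20 methyl (2Z,4S,5S,6E)-5-acetoxy-2-(bromomethyl)-9-[(2R,3R)-3-formyl-2-methyloxiran-2-yl]-6-(methoxycarbonyl)-4-(triethylsilyloxy)nona-2,6-dienoate
Conditions: Dess–Martin periodinane, pyridine, CH2Cl2, 0 °C; used crude
Reagents that add atoms: none
Why: Dess–Martin oxidation gives the cis-epoxy aldehyde under neutral conditions that neither epimerise C5 nor open the epoxide.

**Step 17 (key step)**
Reactants: 20 methyl (2Z,4S,5S,6E)-5-acetoxy-2-(bromomethyl)-9-[(2R,3R)-3-formyl-2-methyloxiran-2-yl]-6-(methoxycarbonyl)-4-(triethylsilyloxy)nona-2,6-dienoate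
Product: 22 methyl (1(10)E,4R,5S,6S,7S,8S,9S)-9-acetoxy-4,5-epoxy-8-(triethylsilyloxy)germacra-1(10),11(13)-dien-12,6-olid-14-oate, via hydroxy ester 21 (not isolated)
Conditions: CrCl2 (10 equiv), THF/DMF (4:1), 2 mM, addition of 20 over 8 h, rt, then 12 h; aq. NH4Cl
Reagents that add atoms: none
Why: Nozaki–Hiyama (chromium Barbier) allylation: divalent chromium turns the allylic bromide into an allylchromium that adds through its γ-carbon C7 to the aldehyde and closes the ten-membered ring, and the O6 chromium alkoxide then acylates on the adjacent acrylate ester to close the γ-lactone; C6 is set by Felkin–Anh attack anti to the C5–O bond of the cis-epoxide and C7 by the cyclic chair transition state, which inside the forming ring is expected to give the trans-fused lactone with H7 cis to H8.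

**Step 18**
Reactants: 22 methyl (1(10)E,4R,5S,6S,7S,8S,9S)-9-acetoxy-4,5-epoxy-8-(triethylsilyloxy)germacra-1(10),11(13)-dien-12,6-olid-14-oate
Product: 23 methyl (1(10)E,4R,5S,6S,7R,8S,9S)-9-acetoxy-4,5-epoxy-8-hydroxygermacra-1(10),11(13)-dien-12,6-olid-14-oate
Conditions: HF·pyridine, pyridine, THF, 0 °C
Reagents that add atoms: none
Why: Buffered fluoride cleavage of the silicon–oxygen bond frees the C8 hydroxyl without opening the epoxide or lactone; no stereocentre is affected (the descriptor at C7 changes only through substituent priority).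

**Step 19**
Reactants: 23 methyl (1(10)E,4R,5S,6S,7R,8S,9S)-9-acetoxy-4,5-epoxy-8-hydroxygermacra-1(10),11(13)-dien-12,6-olid-14-oate
Product: 24 methyl (1(10)E,4R,5S,6S,7R,8S,9S)-9-acetoxy-4,5-epoxy-8-(2-methylprop-2-enoyloxy)germacra-1(10),11(13)-dien-12,6-olid-14-oate (CNP0153978.8)
Conditions: methacrylic anhydride, Et3N, 4-(dimethylamino)pyridine (cat.), CH2Cl2, 0 °C
Reagents that add atoms: methacrylic anhydride, CC(=C)C(=O)OC(=O)C(C)=C
Why: Nucleophile-catalysed acylation of the secondary C8 alcohol with retention completes the target; low temperature suppresses acetyl migration and conjugate addition to the α-methylene lactone.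

**Compound list**

1 | nerol [(2Z)-3,7-dimethylocta-2,6-dien-1-ol] | CC(C)=CCC/C(C)=C\CO | starting material
2 | [(2S,3R)-3-methyl-3-(4-methylpent-3-en-1-yl)oxiran-2-yl]methanol | OC[C@@H]1O[C@]1(C)CCC=C(C)C | intermediate
3 | (2S,3R)-2-[(4-methoxybenzyloxy)methyl]-3-methyl-3-(4-methylpent-3-en-1-yl)oxirane | COc1ccc(COC[C@@H]2O[C@]2(C)CCC=C(C)C)cc1 | intermediate
4 | 3-{2-[(2R,3S)-3-[(4-methoxybenzyloxy)methyl]-2-methyloxiran-2-yl]ethyl}-5,5-dimethyl-1,2,4-trioxolane (ozonide; trioxolane carbon unassigned) | COc1ccc(COC[C@@H]2O[C@]2(C)CCC3OOC(C)(C)O3)cc1 | intermediate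
5 | 3-[(2R,3S)-3-[(4-methoxybenzyloxy)methyl]-2-methyloxiran-2-yl]propanal | COc1ccc(COC[C@@H]2O[C@]2(C)CCC=O)cc1 | intermediate
6 | methyl (2Z)-2-iodo-5-[(2R,3S)-3-[(4-methoxybenzyloxy)methyl]-2-methyloxiran-2-yl]pent-2-enoate | COc1ccc(COC[C@@H]2O[C@]2(C)CC/C=C(/C(=O)OC)I)cc1 | intermediate
7 | methyl (4S)-2,2-dimethyl-1,3-dioxolane-4-carboxylate | COC(=O)[C@@H]1COC(C)(C)O1 | starting material
8 | methyl (2S)-2,3-dihydroxypropanoate | COC(=O)[C@@H](O)CO | intermediate
9 | methyl (2S)-2,3-bis(triethylsilyloxy)propanoate | COC(=O)[C@@H](O[Si](CC)(CC)CC)CO[Si](CC)(CC)CC | intermediate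
10 | (2S)-2,3-bis(triethylsilyloxy)propanal | O=C[C@@H](O[Si](CC)(CC)CC)CO[Si](CC)(CC)CC | intermediate
11 | methyl (2E)-2-[(2S)-1-hydroxy-2,3-bis(triethylsilyloxy)propyl]-5-[(2R,3S)-3-[(4-methoxybenzyloxy)methyl]-2-methyloxiran-2-yl]pent-2-enoate (both C9 epimers) | COc1ccc(COC[C@@H]2O[C@]2(C)CC/C=C(/C(=O)OC)C(O)[C@@H](O[Si](CC)(CC)CC)CO[Si](CC)(CC)CC)cc1 | intermediate
12 | methyl (2E)-2-[(2S)-2,3-bis(triethylsilyloxy)propanoyl]-5-[(2R,3S)-3-[(4-methoxybenzyloxy)methyl]-2-methyloxiran-2-yl]pent-2-enoate | COc1ccc(COC[C@@H]2O[C@]2(C)CC/C=C(/C(=O)OC)C(=O)[C@@H](O[Si](CC)(CC)CC)CO[Si](CC)(CC)CC)cc1 | intermediate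
13 | methyl (2E)-2-[(1S,2S)-1-hydroxy-2,3-bis(triethylsilyloxy)propyl]-5-[(2R,3S)-3-[(4-methoxybenzyloxy)methyl]-2-methyloxiran-2-yl]pent-2-enoate | COc1ccc(COC[C@@H]2O[C@]2(C)CC/C=C(/C(=O)OC)[C@H](O)[C@@H](O[Si](CC)(CC)CC)CO[Si](CC)(CC)CC)cc1 | intermediate
14 | methyl (2E)-2-[(1S,2S)-1-acetoxy-2,3-bis(triethylsilyloxy)propyl]-5-[(2R,3S)-3-[(4-methoxybenzyloxy)methyl]-2-methyloxiran-2-yl]pent-2-enoate | COc1ccc(COC[C@@H]2O[C@]2(C)CC/C=C(/C(=O)OC)[C@H](OC(C)=O)[C@@H](O[Si](CC)(CC)CC)CO[Si](CC)(CC)CC)cc1 | intermediate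
15 | methyl (2E)-2-[(1S,2R)-1-acetoxy-3-oxo-2-(triethylsilyloxy)propyl]-5-[(2R,3S)-3-[(4-methoxybenzyloxy)methyl]-2-methyloxiran-2-yl]pent-2-enoate | COc1ccc(COC[C@@H]2O[C@]2(C)CC/C=C(/C(=O)OC)[C@H](OC(C)=O)[C@@H](O[Si](CC)(CC)CC)C=O)cc1 | intermediate
16 | methyl 2-bromoprop-2-enoate | C=C(Br)C(=O)OC | starting material
17 | methyl (4S,5S,6E)-5-acetoxy-3-hydroxy-6-(methoxycarbonyl)-2-methylidene-9-[(2R,3S)-3-[(4-methoxybenzyloxy)methyl]-2-methyloxiran-2-yl]-4-(triethylsilyloxy)non-6-enoate (both C7 epimers) | COc1ccc(COC[C@@H]2O[C@]2(C)CC/C=C(/C(=O)OC)[C@H](OC(C)=O)[C@@H](O[Si](CC)(CC)CC)C(O)C(=C)C(=O)OC)cc1 | intermediate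
18 | methyl (2Z,4S,5S,6E)-5-acetoxy-2-(bromomethyl)-6-(methoxycarbonyl)-9-[(2R,3S)-3-[(4-methoxybenzyloxy)methyl]-2-methyloxiran-2-yl]-4-(triethylsilyloxy)nona-2,6-dienoate | COc1ccc(COC[C@@H]2O[C@]2(C)CC/C=C(/C(=O)OC)[C@H](OC(C)=O)[C@@H](O[Si](CC)(CC)CC)/C=C(\CBr)C(=O)OC)cc1 | intermediate
19 | methyl (2Z,4S,5S,6E)-5-acetoxy-2-(bromomethyl)-9-[(2R,3S)-3-(hydroxymethyl)-2-methyloxiran-2-yl]-6-(methoxycarbonyl)-4-(triethylsilyloxy)nona-2,6-dienoate | OC[C@@H]1O[C@]1(C)CC/C=C(/C(=O)OC)[C@H](OC(C)=O)[C@@H](O[Si](CC)(CC)CC)/C=C(\CBr)C(=O)OC | intermediate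
20 | methyl (2Z,4S,5S,6E)-5-acetoxy-2-(bromomethyl)-9-[(2R,3R)-3-formyl-2-methyloxiran-2-yl]-6-(methoxycarbonyl)-4-(triethylsilyloxy)nona-2,6-dienoate | O=C[C@@H]1O[C@]1(C)CC/C=C(/C(=O)OC)[C@H](OC(C)=O)[C@@H](O[Si](CC)(CC)CC)/C=C(\CBr)C(=O)OC | intermediate
21 | dimethyl (1(10)E,4R,5S,6S,7S,8S,9S)-9-acetoxy-4,5-epoxy-6-hydroxy-8-(triethylsilyloxy)germacra-1(10),11(13)-diene-12,14-dioate (present as its chromium alkoxide) | CC[Si](CC)(CC)O[C@H]1[C@@H](C(=C)C(=O)OC)[C@H](O)[C@@H]2O[C@]2(C)CC/C=C(/C(=O)OC)[C@@H]1OC(C)=O | intermediate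
22 | methyl (1(10)E,4R,5S,6S,7S,8S,9S)-9-acetoxy-4,5-epoxy-8-(triethylsilyloxy)germacra-1(10),11(13)-dien-12,6-olid-14-oate | CC[Si](CC)(CC)O[C@H]1[C@H]2C(=C)C(=O)O[C@@H]2[C@@H]2O[C@]2(C)CC/C=C(/C(=O)OC)[C@@H]1OC(C)=O | intermediate
23 | methyl (1(10)E,4R,5S,6S,7R,8S,9S)-9-acetoxy-4,5-epoxy-8-hydroxygermacra-1(10),11(13)-dien-12,6-olid-14-oate | O[C@H]1[C@H]2C(=C)C(=O)O[C@@H]2[C@@H]2O[C@]2(C)CC/C=C(/C(=O)OC)[C@@H]1OC(C)=O | intermediate
24 | methyl (1(10)E,4R,5S,6S,7R,8S,9S)-9-acetoxy-4,5-epoxy-8-(2-methylprop-2-enoyloxy)germacra-1(10),11(13)-dien-12,6-olid-14-oate (CNP0153978.8) | C=C(C)C(=O)O[C@H]1[C@H]2C(=C)C(=O)O[C@@H]2[C@@H]2O[C@]2(C)CC/C=C(/C(=O)OC)[C@@H]1OC(C)=O | target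

**Step count**

Total: 19 steps. Longest linear sequence: 16 steps (steps 1–4 and 8–19 from nerol); the glycerate branch (steps 5–7) joins at step 8.

**Steps most likely to fail**

Step 17 (ring closure and lactonization; risks are oligomers or the cis-fused lactone).

Step 13 (chromium coupling of the 2-bromoacrylate with the elimination-prone aldehyde). The fallback sets out from 15 and returns at 17, building the acrylate by aldol addition and selenoxide elimination. The lithium enolate of methyl 3-(phenylselanyl)propanoate (LiN(iPr)2, THF, −78 °C) adds to 15 to give the β-hydroxy selenide F1. Oxidation with H2O2/pyridine at 0 °C then eliminates the selenoxide toward the ester α-carbon and delivers 17.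

Step 10 (face selectivity and 1,2- versus 1,4-reduction of the doubly activated enone, whose alkene can also isomerise). The fallback sets out from 11 and returns at 13, avoiding the ketone altogether. The major (9R) Felkin epimer of 11 is separated and inverted by Mitsunobu reaction (4-nitrobenzoic acid, PPh3, diisopropyl azodicarboxylate, toluene) to the (9S) 4-nitrobenzoate F2. Brief K2CO3/MeOH at 0 °C cleaves the ester to 13.

**Further compounds**

F1 | step 13 | methyl (4S,5S,6E)-5-acetoxy-3-hydroxy-6-(methoxycarbonyl)-9-[(2R,3S)-3-[(4-methoxybenzyloxy)methyl]-2-methyloxiran-2-yl]-2-[(phenylselanyl)methyl]-4-(triethylsilyloxy)non-6-enoate (mixture at C-2 and C-3) | COc1ccc(COC[C@@H]2O[C@]2(C)CC/C=C(/C(=O)OC)[C@H](OC(C)=O)[C@@H](O[Si](CC)(CC)CC)C(O)C(C[Se]c3ccccc3)C(=O)OC)cc1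
F2 | step 10 | methyl (2E)-2-[(1S,2S)-1-(4-nitrobenzoyloxy)-2,3-bis(triethylsilyloxy)propyl]-5-[(2R,3S)-3-[(4-methoxybenzyloxy)methyl]-2-methyloxiran-2-yl]pent-2-enoate | COc1ccc(COC[C@@H]2O[C@]2(C)CC/C=C(/C(=O)OC)[C@H](OC(=O)c3ccc(cc3)[N+]([O-])=O)[C@@H](O[Si](CC)(CC)CC)CO[Si](CC)(CC)CC)cc1
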